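**Plan**
1. Locants used throughout (eudesmane-type): ring C5(=C10)–C6(OAc)–C7–C8(O)–C9H2–C10; C14 is the CH2O carbon on C10; side chain C4(H)(Me)–C3–C2–C1–OAc on C5; lactone C7–C11(=C13H2)–C12(=O)–O–C8. The target is (4S,6S,7S,8R), 6,7-cis and 7,8-trans.
2. Retrosynthesis: (i) the three ester C–O bonds and the lactone (C12–O8, C11=C13) are cut back to an 8-silyloxy 12-aldehyde acetal; (ii) C6–OH and C14–OH go back to a C6 ketone and a C14 methyl ester; (iii) both ring bonds of C5 (C5–C6 and C5–C10) are cut, leaving a cyclopentanone β-keto ester (ring C6–C7–C8–C9–C10) and a one-carbon carbenoid that already carries the side chain; (iv) the cyclopentanone is cut at C6–C10 (Dieckmann) and C7–C8 (aldol).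
3. Enabling feature: the cyclohexene holds the array O–C14–C10=C5–C6–O, an oxygenated carbon on each side of the tetrasubstituted alkene. This is the reduced form of a 4-oxo-2-enoate, which is what insertion of a carbenoid carbon into the C(=O)–Cα ring bond of a β-keto ester gives after iodination/elimination.
4. Forward: Evans aldol and Dieckmann closure give the five-membered ring; insertion of C5 enlarges it to the cyclohexenone, joins the two fragments and sets the tetrasubstituted alkene; the lactone ring is closed last (lactol, then oxidation) once the three acyl groups are in place.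
5. Stereochemistry: C7 and C8 come from the Evans syn-aldol with the (S)-benzyl auxiliary (syn in the chain = trans on the ring); C4 is bought with (S)-β-citronellene; C6 is set by CBS reduction (reagent control, OH cis to the C7 chain).

Key step: step 10

Remark: 1, 2, 4 and 10 are taken as commercial; 10 is defined by its CIP descriptor, (3S)-3,7-dimethylocta-1,6-diene.
Remark: 9, 16 and 17 are epimer mixtures at centres that become sp2 in 18; their SMILES leave these centres open.

**Route**

Step 1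
Reactants: 1 (S)-4-benzyl-1,3-oxazolidin-2-one; 2 pent-4-enoyl chloride
Product: 3 (4S)-4-benzyl-3-(pent-4-enoyl)-1,3-oxazolidin-2-one
Conditions: n-BuLi, THF, −78 °C; then 2, −78 → 0 °C
Reagents that add atoms: none
Why: N-acylation of the lithiated oxazolidinone by the acid chloride (imide formation) attaches the Evans auxiliary; no stereocentre is formed.

Step 2
Reactants: 3 N-pentenoyl oxazolidinone; 4 methyl 4-oxobutanoate
Product: 5 methyl (4R,5S)-5-[(4S)-4-benzyl-2-oxo-1,3-oxazolidine-3-carbonyl]-4-hydroxyoct-7-enoate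
Conditions: Bu2BOTf, i-Pr2NEt, CH2Cl2, 0 °C; 4, −78 → 0 °C; pH 7 buffer/MeOH/H2O2, 0 °C; product silylated without delay
Reagents that add atoms: none
Why: Evans syn-aldol reaction: the (Z)-boron enolate reacts through a Zimmerman–Traxler chair on the face opposite the benzyl group, which sets the future C7 and C8 (syn in the chain, trans on the later ring) in the absolute sense fixed by the (S)-auxiliary.

Step 3
Reactants: 5 aldol adduct
Product: 6 methyl (4R,5S)-5-[(4S)-4-benzyl-2-oxo-1,3-oxazolidine-3-carbonyl]-4-[(tert-butyldimethylsilyl)oxy]oct-7-enoate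
Conditions: TBSOTf, 2,6-lutidine, CH2Cl2, −78 → 0 °C
Reagents that add atoms: tert-butyldimethylsilyl triflate, CC(C)(C)[Si](C)(C)OS(=O)(=O)C(F)(F)F
Why: Silyl ether formation at the secondary alcohol blocks retro-aldol and lactonisation onto the methyl ester; the stereocentres are untouched.

Step 4
Reactants: 6 silylated aldol
Product: 8 methyl (4R,5S)-5-[(4S)-4-benzyl-2-oxo-1,3-oxazolidine-3-carbonyl]-4-[(tert-butyldimethylsilyl)oxy]-7,7-dimethoxyheptanoate, via aldehyde 7 (not isolated)
Conditions: O3, CH2Cl2/MeOH, −78 °C; Me2S, −78 °C → rt; then HC(OMe)3, PPTS (cat.), MeOH, rt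
Reagents that add atoms: ozone, [O-][O+]=O (oxygen of 7 only); trimethyl orthoformate, COC(OC)OC (the two methoxy groups of 8)
Why: Ozonolysis of the only alkene followed by acid-catalysed acetalisation masks the future C12 aldehyde as a base- and hydride-stable dimethyl acetal; imide, ester and silyl ether tolerate PPTS/MeOH.

Step 5
Reactants: 8 acetal imide
Product: 9 methyl (3S,4R)-4-[(tert-butyldimethylsilyl)oxy]-3-(2,2-dimethoxyethyl)-2-oxocyclopentane-1-carboxylate
Conditions: LiHMDS (2.2 equiv), THF, −78 → −20 °C; AcOH quench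
Reagents that add atoms: none
Why: Dieckmann (intramolecular Claisen) condensation: the ester enolate at the future C10 acylates the more electrophilic imide carbonyl (5-exo-trig) with loss of the auxiliary, the α-branched imide C–H being kinetically non-acidic (allylic strain), so the aldol stereocentres survive and the product is protected as its enolate.

Step 6
Reactants: 10 (S)-β-citronellene
Product: 11 (4S)-4-methylhex-5-en-1-ol
Conditions: O3 (1 equiv, indicator dye), CH2Cl2/MeOH, −78 °C; then NaBH4, −78 → 0 °C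
Reagents that add atoms: ozone, [O-][O+]=O
Why: Chemoselective ozonolysis of the electron-rich trisubstituted alkene with reductive work-up leaves the vinyl group and the bought stereocentre (future C4) untouched.

Step 7
Reactants: 11 hexenol
Product: 12 1-methoxy-4-({[(4S)-4-methylhex-5-en-1-yl]oxy}methyl)benzene
Conditions: NaH, 4-methoxybenzyl chloride, Bu4NI (cat.), DMF, 0 °C → rt
Reagents that add atoms: 4-methoxybenzyl chloride, COc1ccc(CCl)cc1
Why: Williamson etherification protects the primary alcohol as a PMB ether that survives the organozinc, hydride and acylation steps and is removed oxidatively.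

Step 8
Reactants: 12 PMB ether
Product: 13 (2S)-5-[(4-methoxybenzyl)oxy]-2-methylpentanal
Conditions: O3 (1 equiv, indicator dye), CH2Cl2, −78 °C; PPh3; used at once
Reagents that add atoms: ozone, [O-][O+]=O
Why: Ozonolysis of the terminal alkene with phosphine work-up gives the α-chiral aldehyde, which is carried on directly to avoid epimerisation.

Step 9
Reactants: 13 aldehyde
Product: 15 1-({[(4S)-5,5-diiodo-4-methylpentyl]oxy}methyl)-4-methoxybenzene, via hydrazone 14 (not isolated)
Conditions: N2H4·H2O (excess), EtOH, 0 °C → rt, concentrate; then I2, Et3N, Et2O, 0 °C (inverse addition)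
Reagents that add atoms: hydrazine, NN (nitrogens of 14 only); iodine, II
Why: Hydrazone formation and iodine oxidation (Barton-type hydrazone iodination, via the diazoalkane) give the 1,1-diiodide without involving the adjacent stereocentre, and the mild amine base at low temperature limits elimination to the vinyl iodide.

Step 10
Reactants: 9 cyclopentanone β-keto ester; 15 1,1-diiodide
Product: 18 methyl (4S,5R)-5-[(tert-butyldimethylsilyl)oxy]-4-(2,2-dimethoxyethyl)-2-{(2S)-5-[(4-methoxybenzyl)oxy]pentan-2-yl}-3-oxocyclohex-1-ene-1-carboxylate, via zinc ester enolate 16 (not isolated), via tertiary iodide 17 (not isolated)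
Conditions: Et2Zn (5 equiv), 15 (2.5 equiv), CH2Cl2, 0 °C; then 9, 0 °C → rt; I2, 0 °C; aqueous thiosulfate work-up; then DBU (1.2 equiv), Et2O, 0 °C
Reagents that add atoms: diethylzinc, CC[Zn]CC (ethylzinc of 16 only); iodine, II (iodine of 17 only)
Why: Proposed new method: Et2Zn forms the zinc enolate of the β-keto ester and, by I/Zn exchange with 15, the α-iodoalkylzinc carbenoid; C-alkylation at the ester-bearing ring carbon and 3-exo-trig attack of the new C–Zn carbon on the ring ketone give a zinc cyclopropoxide, whose strain-driven retro-aldol cleavage of the former C(=O)–Cα ring bond enlarges the five-membered ring to the six-membered one and leaves the ester-stabilised organozinc 16. The closest known reaction type is the zinc-carbenoid chain extension of β-keto esters to γ-keto esters, known with CH2I2 and 1,1-diiodoethane and in tandem with iodination/elimination to 4-oxo-2-enoates; new here are the α-branched secondary-alkyl carbenoid and its use on a ring-substituted β-keto ester with ring enlargement. The only ring that is closed is the transient cyclopropane (3-exo-trig on C=O), and the cyclohexenone arises by one-carbon insertion, not by closure. Iodinolysis of 16 gives tertiary iodide 17, and DBU removes the ketone-activated proton on the inserted carbon (E1cB), which places the tetrasubstituted alkene between C5 and C10. No new stereocentre survives (C5 and C10 become sp2), C4 and C8 are not touched, and C7, although α to the ketone, keeps the trans arrangement that is also the thermodynamic one. The step needs insertion on the ester side of the ketone, which the β-keto ester secures because only that enolate forms with Et2Zn, and it needs the carbenoid to outrun its own 1,2-hydride shift, which low temperature and excess reagent should favour (unreacted 15 is regenerated by the iodine quench).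

Step 11
Reactants: 18 enone ester
Product: 19 methyl (3S,4R,5R)-5-[(tert-butyldimethylsilyl)oxy]-4-(2,2-dimethoxyethyl)-3-hydroxy-2-{(2S)-5-[(4-methoxybenzyl)oxy]pentan-2-yl}cyclohex-1-ene-1-carboxylate
Conditions: (R)-2-methyl-CBS-oxazaborolidine (0.3 equiv), catecholborane (2 equiv), toluene, −78 → −40 °C; MeOH quench
Reagents that add atoms: none
Why: Corey–Bakshi–Shibata reduction: under catalyst control, with the alkene-bearing α-substituted flank as the large group, hydride should go to the ketone face that gives the 6S alcohol (OH cis to the C7 chain), and catecholborane reduces neither the enoate nor the acetal.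

Step 12
Reactants: 19 hydroxy ester
Product: 20 (1S,5R,6R)-5-[(tert-butyldimethylsilyl)oxy]-6-(2,2-dimethoxyethyl)-3-(hydroxymethyl)-2-{(2S)-5-[(4-methoxybenzyl)oxy]pentan-2-yl}cyclohex-2-en-1-ol
Conditions: DIBAL-H (3.5 equiv), CH2Cl2, −78 °C; Rochelle salt work-up
Reagents that add atoms: none
Why: DIBAL-H 1,2-reduction of the conjugated methyl ester gives the allylic alcohol (C14); acetal, silyl ether and PMB ether are inert and no stereocentre is affected.

Step 13
Reactants: 20 diol
Product: 21 [(3S,4R,5R)-5-[(tert-butyldimethylsilyl)oxy]-4-(2,2-dimethoxyethyl)-3-hydroxy-2-{(2S)-5-[(4-methoxybenzyl)oxy]pentan-2-yl}cyclohex-1-en-1-yl]methyl 2-methylprop-2-enoate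
Conditions: methacryloyl chloride (1.05 equiv), Et3N, CH2Cl2, −78 °C
Reagents that add atoms: methacryloyl chloride, C=C(C)C(Cl)=O
Why: Chemoselective acylation of the unhindered primary allylic alcohol at low temperature, in the presence of the secondary C6 alcohol that is shielded by the tetrasubstituted alkene, installs the methacrylate.

Step 14
Reactants: 21 methacrylate
Product: 22 [(3S,4R,5R)-5-[(tert-butyldimethylsilyl)oxy]-4-(2,2-dimethoxyethyl)-3-hydroxy-2-[(2S)-5-hydroxypentan-2-yl]cyclohex-1-en-1-yl]methyl 2-methylprop-2-enoate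
Conditions: DDQ (1.3 equiv), CH2Cl2/pH 7 buffer (10:1), 0 °C
Reagents that add atoms: none
Why: Oxidative PMB ether cleavage with DDQ under buffered conditions frees the C1 alcohol without touching methacrylate, silyl ether or acetal.

Step 15
Reactants: 22 diol
Product: 23 [(3S,4R,5R)-3-acetoxy-2-[(2S)-5-acetoxypentan-2-yl]-5-[(tert-butyldimethylsilyl)oxy]-4-(2,2-dimethoxyethyl)cyclohex-1-en-1-yl]methyl 2-methylprop-2-enoate
Conditions: Ac2O, pyridine, DMAP (cat.), CH2Cl2, 0 °C → rt
Reagents that add atoms: acetic anhydride, CC(=O)OC(C)=O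
Why: DMAP-catalysed acetylation esterifies the primary C1 and the secondary C6 hydroxyl in one operation, with retention at C6.

Step 16
Reactants: 23 diacetate acetal
Product: 24 [(3S,4R,5R)-3-acetoxy-2-[(2S)-5-acetoxypentan-2-yl]-5-[(tert-butyldimethylsilyl)oxy]-4-(2-oxoethyl)cyclohex-1-en-1-yl]methyl 2-methylprop-2-enoate
Conditions: PPTS (0.2 equiv), acetone/H2O (10:1), 40 °C
Reagents that add atoms: water, O
Why: Mild acid-catalysed acetal hydrolysis unmasks the C12 aldehyde while the secondary TBS ether and the three esters survive.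

Step 17
Reactants: 24 aldehyde
Product: 25 [(3S,4R,5R)-3-acetoxy-2-[(2S)-5-acetoxypentan-2-yl]-5-[(tert-butyldimethylsilyl)oxy]-4-(3-oxoprop-1-en-2-yl)cyclohex-1-en-1-yl]methyl 2-methylprop-2-enoate
Conditions: Eschenmoser's salt (3 equiv), Et3N, CH2Cl2, rt
Reagents that add atoms: N,N-dimethylmethyleneiminium iodide, C=[N+](C)C.[I-]
Why: Mannich reaction with Eschenmoser's salt and in situ β-elimination of dimethylamine gives the α-methylene aldehyde under conditions too mild to touch the acetates, the methacrylate or C7 (β to the aldehyde).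

Step 18
Reactants: 25 silyloxy enal
Product: 26 [(3aS,4S,7aR)-4-acetoxy-5-[(2S)-5-acetoxypentan-2-yl]-2-hydroxy-3-methylidene-2,3,3a,4,7,7a-hexahydro-1-benzofuran-6-yl]methyl 2-methylprop-2-enoate
Conditions: HF·pyridine, pyridine, THF, 0 °C → rt
Reagents that add atoms: none
Why: Fluoride desilylation frees the C8 hydroxyl, which adds to the aldehyde (5-exo-trig) to give the trans-fused lactol; the cis C6 oxygen is already acetylated and cannot compete.

Step 19
Reactants: 26 lactol
Product: 27 [(3aS,4S,7aR)-4-acetoxy-5-[(2S)-5-acetoxypentan-2-yl]-3-methylidene-2-oxo-2,3,3a,4,7,7a-hexahydro-1-benzofuran-6-yl]methyl 2-methylprop-2-enoate (target)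
Conditions: Dess–Martin periodinane (1.5 equiv), NaHCO3, CH2Cl2, 0 °C → rt
Reagents that add atoms: none
Why: Dess–Martin oxidation of the lactol to the lactone completes the α-methylene-γ-butyrolactone under buffered neutral conditions that spare the other esters and alkenes.

**Compound list**
1 | (S)-4-benzyl-1,3-oxazolidin-2-one | O=C1N[C@@H](Cc2ccccc2)CO1 | starting material
2 | pent-4-enoyl chloride | C=CCCC(Cl)=O | starting material
3 | (4S)-4-benzyl-3-(pent-4-enoyl)-1,3-oxazolidin-2-one | C=CCCC(=O)N1C(=O)OC[C@@H]1Cc1ccccc1 | intermediate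
4 | methyl 4-oxobutanoate | COC(=O)CCC=O | starting material
5 | methyl (4R,5S)-5-[(4S)-4-benzyl-2-oxo-1,3-oxazolidine-3-carbonyl]-4-hydroxyoct-7-enoate | O=C(N1C(=O)OC[C@@H]1Cc1ccccc1)[C@@H](CC=C)[C@H](O)CCC(=O)OC | intermediate
6 | methyl (4R,5S)-5-[(4S)-4-benzyl-2-oxo-1,3-oxazolidine-3-carbonyl]-4-[(tert-butyldimethylsilyl)oxy]oct-7-enoate | O=C(N1C(=O)OC[C@@H]1Cc1ccccc1)[C@@H](CC=C)[C@H](O[Si](C)(C)C(C)(C)C)CCC(=O)OC | intermediate
7 | methyl (4R,5S)-5-[(4S)-4-benzyl-2-oxo-1,3-oxazolidine-3-carbonyl]-4-[(tert-butyldimethylsilyl)oxy]-7-oxoheptanoate (not isolated) | O=C(N1C(=O)OC[C@@H]1Cc1ccccc1)[C@@H](CC=O)[C@H](O[Si](C)(C)C(C)(C)C)CCC(=O)OC | intermediate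
8 | methyl (4R,5S)-5-[(4S)-4-benzyl-2-oxo-1,3-oxazolidine-3-carbonyl]-4-[(tert-butyldimethylsilyl)oxy]-7,7-dimethoxyheptanoate | O=C(N1C(=O)OC[C@@H]1Cc1ccccc1)[C@@H](CC(OC)OC)[C@H](O[Si](C)(C)C(C)(C)C)CCC(=O)OC | intermediate
9 | methyl (3S,4R)-4-[(tert-butyldimethylsilyl)oxy]-3-(2,2-dimethoxyethyl)-2-oxocyclopentane-1-carboxylate (3,4-trans; C1 epimers/enol) | COC(=O)C1C(=O)[C@@H](CC(OC)OC)[C@H](O[Si](C)(C)C(C)(C)C)C1 | intermediate
10 | (S)-β-citronellene, (3S)-3,7-dimethylocta-1,6-diene | C=C[C@@H](C)CCC=C(C)C | starting material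
11 | (4S)-4-methylhex-5-en-1-ol | C=C[C@@H](C)CCCO | intermediate
12 | 1-methoxy-4-({[(4S)-4-methylhex-5-en-1-yl]oxy}methyl)benzene | C=C[C@@H](C)CCCOCc1ccc(OC)cc1 | intermediate
13 | (2S)-5-[(4-methoxybenzyl)oxy]-2-methylpentanal | O=C[C@@H](C)CCCOCc1ccc(OC)cc1 | intermediate
14 | hydrazone of 13, [(2S)-5-[(4-methoxybenzyl)oxy]-2-methylpentylidene]hydrazine (not isolated) | NN=C[C@@H](C)CCCOCc1ccc(OC)cc1 | intermediate
15 | 1-({[(4S)-5,5-diiodo-4-methylpentyl]oxy}methyl)-4-methoxybenzene | IC(I)[C@@H](C)CCCOCc1ccc(OC)cc1 | intermediate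
16 | ring-enlarged ethylzinc ester enolate (zinc on the ester oxygen, C5 sp3, not isolated) | CC[Zn]OC(OC)=C1C([C@@H](C)CCCOCc2ccc(OC)cc2)C(=O)[C@@H](CC(OC)OC)[C@H](O[Si](C)(C)C(C)(C)C)C1 | intermediate
17 | methyl (4S,5R)-5-[(tert-butyldimethylsilyl)oxy]-4-(2,2-dimethoxyethyl)-1-iodo-2-{(2S)-5-[(4-methoxybenzyl)oxy]pentan-2-yl}-3-oxocyclohexane-1-carboxylate (not isolated) | COC(=O)C1(I)C([C@@H](C)CCCOCc2ccc(OC)cc2)C(=O)[C@@H](CC(OC)OC)[C@H](O[Si](C)(C)C(C)(C)C)C1 | intermediate
18 | methyl (4S,5R)-5-[(tert-butyldimethylsilyl)oxy]-4-(2,2-dimethoxyethyl)-2-{(2S)-5-[(4-methoxybenzyl)oxy]pentan-2-yl}-3-oxocyclohex-1-ene-1-carboxylate | COC(=O)C1=C([C@@H](C)CCCOCc2ccc(OC)cc2)C(=O)[C@@H](CC(OC)OC)[C@H](O[Si](C)(C)C(C)(C)C)C1 | intermediate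
19 | methyl (3S,4R,5R)-5-[(tert-butyldimethylsilyl)oxy]-4-(2,2-dimethoxyethyl)-3-hydroxy-2-{(2S)-5-[(4-methoxybenzyl)oxy]pentan-2-yl}cyclohex-1-ene-1-carboxylate | COC(=O)C1=C([C@@H](C)CCCOCc2ccc(OC)cc2)[C@@H](O)[C@@H](CC(OC)OC)[C@H](O[Si](C)(C)C(C)(C)C)C1 | intermediate
20 | (1S,5R,6R)-5-[(tert-butyldimethylsilyl)oxy]-6-(2,2-dimethoxyethyl)-3-(hydroxymethyl)-2-{(2S)-5-[(4-methoxybenzyl)oxy]pentan-2-yl}cyclohex-2-en-1-ol | OCC1=C([C@@H](C)CCCOCc2ccc(OC)cc2)[C@@H](O)[C@@H](CC(OC)OC)[C@H](O[Si](C)(C)C(C)(C)C)C1 | intermediate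
21 | [(3S,4R,5R)-5-[(tert-butyldimethylsilyl)oxy]-4-(2,2-dimethoxyethyl)-3-hydroxy-2-{(2S)-5-[(4-methoxybenzyl)oxy]pentan-2-yl}cyclohex-1-en-1-yl]methyl 2-methylprop-2-enoate | C=C(C)C(=O)OCC1=C([C@@H](C)CCCOCc2ccc(OC)cc2)[C@@H](O)[C@@H](CC(OC)OC)[C@H](O[Si](C)(C)C(C)(C)C)C1 | intermediate
22 | [(3S,4R,5R)-5-[(tert-butyldimethylsilyl)oxy]-4-(2,2-dimethoxyethyl)-3-hydroxy-2-[(2S)-5-hydroxypentan-2-yl]cyclohex-1-en-1-yl]methyl 2-methylprop-2-enoate | C=C(C)C(=O)OCC1=C([C@@H](C)CCCO)[C@@H](O)[C@@H](CC(OC)OC)[C@H](O[Si](C)(C)C(C)(C)C)C1 | intermediate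
23 | [(3S,4R,5R)-3-acetoxy-2-[(2S)-5-acetoxypentan-2-yl]-5-[(tert-butyldimethylsilyl)oxy]-4-(2,2-dimethoxyethyl)cyclohex-1-en-1-yl]methyl 2-methylprop-2-enoate | C=C(C)C(=O)OCC1=C([C@@H](C)CCCOC(C)=O)[C@@H](OC(C)=O)[C@@H](CC(OC)OC)[C@H](O[Si](C)(C)C(C)(C)C)C1 | intermediate
24 | [(3S,4R,5R)-3-acetoxy-2-[(2S)-5-acetoxypentan-2-yl]-5-[(tert-butyldimethylsilyl)oxy]-4-(2-oxoethyl)cyclohex-1-en-1-yl]methyl 2-methylprop-2-enoate | C=C(C)C(=O)OCC1=C([C@@H](C)CCCOC(C)=O)[C@@H](OC(C)=O)[C@@H](CC=O)[C@H](O[Si](C)(C)C(C)(C)C)C1 | intermediate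
25 | [(3S,4R,5R)-3-acetoxy-2-[(2S)-5-acetoxypentan-2-yl]-5-[(tert-butyldimethylsilyl)oxy]-4-(3-oxoprop-1-en-2-yl)cyclohex-1-en-1-yl]methyl 2-methylprop-2-enoate | C=C(C)C(=O)OCC1=C([C@@H](C)CCCOC(C)=O)[C@@H](OC(C)=O)[C@@H](C(=C)C=O)[C@H](O[Si](C)(C)C(C)(C)C)C1 | intermediate
26 | [(3aS,4S,7aR)-4-acetoxy-5-[(2S)-5-acetoxypentan-2-yl]-2-hydroxy-3-methylidene-2,3,3a,4,7,7a-hexahydro-1-benzofuran-6-yl]methyl 2-methylprop-2-enoate (lactol, both anomers) | C=C(C)C(=O)OCC1=C([C@@H](C)CCCOC(C)=O)[C@@H](OC(C)=O)[C@H]2C(=C)C(O)O[C@@H]2C1 | intermediate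
27 | [(3aS,4S,7aR)-4-acetoxy-5-[(2S)-5-acetoxypentan-2-yl]-3-methylidene-2-oxo-2,3,3a,4,7,7a-hexahydro-1-benzofuran-6-yl]methyl 2-methylprop-2-enoate, (4S,6S,7S,8R) in the locants of the plan | C=C(C)C(=O)OCC1=C([C@@H](C)CCCOC(C)=O)[C@@H](OC(C)=O)[C@H]2C(=C)C(=O)O[C@@H]2C1 | target

**Count and risks**
Total: 19 steps. Longest linear sequence: 15 steps (steps 1–5, then 10–19); the side-chain branch (steps 6–9) joins at step 10.

Step 10 (carbenoid insertion, proposed new method). C-alkylation of the hindered, ring-substituted zinc enolate by the α-branched carbenoid may be slower than the carbenoid's own 1,2-hydride shift to an alkene. During the DBU treatment, enolisation towards C7 may expel silanolate and start aromatisation of the ring. The fallback uses known chemistry, a radical instead of a carbenoid; it sets out from 9 and aldehyde 13 and returns at 18. Compound 9 is silylated (TMSCl, Et3N, MeCN) to the trimethylsilyl enol ether F1. A Lewis-base-catalysed Mukaiyama aldol addition to 13 (LiOAc cat., DMF, −45 °C; citric acid work-up) should give the aldol F2, in which the quaternary ester-bearing carbon is bonded to the future C5. The secondary hydroxyl is converted into the O-phenyl thionocarbonate F3 (PhOC(S)Cl, pyridine, DMAP). Slow addition of Bu3SnH/AIBN (benzene, 80 °C) generates the C5 radical as in a Barton–McCombie deoxygenation; it adds to the ring ketone, and β-scission of the cyclopropyloxy radical to the ester-stabilised radical (Dowd–Beckwith one-carbon ring expansion) gives the saturated γ-keto ester F4. Dehydrogenation across C5–C10 with IBX·4-methoxypyridine N-oxide (DMSO, rt) should then give 18.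

Step 11 (CBS reduction). Facial selectivity may be poor if the substrate's own bias (axial attack anti to the C7 hydrogen) opposes the catalyst, and conjugate reduction of the doubly activated alkene may compete. The fallback is substrate-directed instead of reagent-controlled; it sets out from 18 and returns at 19. The silyl ether is removed with pyridine-buffered HF·pyridine (THF, 0 °C) to give the β-hydroxy ketone F5. Evans–Saksena reduction (Me4NBH(OAc)3, MeCN/AcOH, −30 °C) delivers hydride intramolecularly from the face of the C8 oxygen and should give the 6,8-anti diol F6, with C6–OH cis to the C7 chain. The unhindered C8 hydroxyl is then re-silylated selectively (TBSCl, imidazole, DMF, 0 °C), the C6 hydroxyl being shielded by the tetrasubstituted alkene, which returns 19.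

Step 5 (Dieckmann closure on the imide). Enolisation at the imide α-carbon may be followed by β-elimination of silanolate, or the ester enolate may attack the ring carbonyl of the auxiliary. The fallback removes the auxiliary first; it sets out from 8 and returns at 9. LiOH/H2O2 (THF/H2O, 0 °C) cleaves the imide selectively to the acid F7 with recovery of 1. TMSCHN2 (toluene/MeOH) gives the dimethyl ester F8. A conventional Dieckmann condensation (KOt-Bu, THF, 0 °C) closes F8 to 9; the alternative closure is reversible because its product has no acidic proton between the carbonyls.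

Further compounds
F1 | step 10 | methyl (3S,4R)-4-[(tert-butyldimethylsilyl)oxy]-3-(2,2-dimethoxyethyl)-2-[(trimethylsilyl)oxy]cyclopent-1-ene-1-carboxylate | COC(=O)C1=C(O[Si](C)(C)C)[C@@H](CC(OC)OC)[C@H](O[Si](C)(C)C(C)(C)C)C1
F2 | step 10 | methyl (3S,4R)-4-[(tert-butyldimethylsilyl)oxy]-3-(2,2-dimethoxyethyl)-1-{(2S)-1-hydroxy-5-[(4-methoxybenzyl)oxy]-2-methylpentyl}-2-oxocyclopentane-1-carboxylate (epimers at C1 and the carbinol carbon) | COC(=O)C1(C(O)[C@@H](C)CCCOCc2ccc(OC)cc2)C(=O)[C@@H](CC(OC)OC)[C@H](O[Si](C)(C)C(C)(C)C)C1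
F3 | step 10 | methyl (3S,4R)-4-[(tert-butyldimethylsilyl)oxy]-3-(2,2-dimethoxyethyl)-1-{(2S)-5-[(4-methoxybenzyl)oxy]-2-methyl-1-[(phenoxycarbonothioyl)oxy]pentyl}-2-oxocyclopentane-1-carboxylate | COC(=O)C1(C(OC(=S)Oc2ccccc2)[C@@H](C)CCCOCc2ccc(OC)cc2)C(=O)[C@@H](CC(OC)OC)[C@H](O[Si](C)(C)C(C)(C)C)C1
F4 | step 10 | methyl (4S,5R)-5-[(tert-butyldimethylsilyl)oxy]-4-(2,2-dimethoxyethyl)-2-{(2S)-5-[(4-methoxybenzyl)oxy]pentan-2-yl}-3-oxocyclohexane-1-carboxylate (epimers at C1 and C2) | COC(=O)C1C([C@@H](C)CCCOCc2ccc(OC)cc2)C(=O)[C@@H](CC(OC)OC)[C@H](O[Si](C)(C)C(C)(C)C)C1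
F5 | step 11 | methyl (4S,5R)-4-(2,2-dimethoxyethyl)-5-hydroxy-2-{(2S)-5-[(4-methoxybenzyl)oxy]pentan-2-yl}-3-oxocyclohex-1-ene-1-carboxylate | COC(=O)C1=C([C@@H](C)CCCOCc2ccc(OC)cc2)C(=O)[C@@H](CC(OC)OC)[C@H](O)C1
F6 | step 11 | methyl (3S,4S,5R)-4-(2,2-dimethoxyethyl)-3,5-dihydroxy-2-{(2S)-5-[(4-methoxybenzyl)oxy]pentan-2-yl}cyclohex-1-ene-1-carboxylate | COC(=O)C1=C([C@@H](C)CCCOCc2ccc(OC)cc2)[C@@H](O)[C@@H](CC(OC)OC)[C@H](O)C1
F7 | step 5 | (2S,3R)-3-[(tert-butyldimethylsilyl)oxy]-2-(2,2-dimethoxyethyl)-6-methoxy-6-oxohexanoic acid | OC(=O)[C@@H](CC(OC)OC)[C@H](O[Si](C)(C)C(C)(C)C)CCC(=O)OC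
F8 | step 5 | dimethyl (2S,3R)-3-[(tert-butyldimethylsilyl)oxy]-2-(2,2-dimethoxyethyl)hexanedioate | COC(=O)[C@@H](CC(OC)OC)[C@H](O[Si](C)(C)C(C)(C)C)CCC(=O)OC
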